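**Plan**

- Retrosynthetic cuts, in order: ester → C1 primary alcohol; C5–CH3 → C5–CH2OH; ring bond O2–C3 → C5 hydroperoxide + C3 oxetane; O1–C5 → H2O2 + 2,2-disubstituted epoxide; then C1–C2 and C3–CH3 (alkyne carboalumination, CH2O), C3–C4 (acetylide on a glycidol), C5–C6 (carbomagnesiation of propargyl alcohol), C8–C9 (copper-catalysed coupling).
- Forward: the chain is joined from the phenyl end (C9–C13, then C6–C8, C5, C4/C3, C2/C1). The oxetane ring is made first, the epoxide ring second, and the 1,2-dioxolane last, with both of its C–O bonds formed in one flask from H2O2.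
- Stereochemistry: C7 is bought. C5 and C3 come from two Sharpless epoxidations (L-(+)-tartrate each) and are each inverted once in the key flask; minor isomers are diastereomers.
- Enabling feature: the ester carbon C1 stands 1,3 to ring oxygen O2 (O2–C3–C2–C1), so O, C3, C2 and C1 can be carried as an oxetane ring whose strained tertiary C3–O bond is the leaving group. C3 and C5 are 1,3 through C4, so the C5 hydroperoxide closes 5-exo and frees C1 as an alcohol.
- Helpers and their removal: the oxetane (oxidised to the ester arm, steps 14–15), the C5 hydroxymethyl left by the epoxide (deoxygenated, steps 16–17), the silyl ethers (step 11).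

Key step: step 13

Remark: the ring is numbered O1–O2–C3–C4–C5, with the acetate arm (C2, C1) on C3 and the side chain (C6–C13) on C5; this numbering is used for all intermediates. Both epoxidations are assumed to follow the usual facial rule of the tartrate catalyst, the remote stereocentres having no say.

**Route**

Step 1
Reactants: 1 (2R)-3-bromo-2-methylpropan-1-ol
Product: 2 (2R)-3-bromo-2-methylpropyl trifluoromethanesulfonate
Conditions: Tf2O, pyridine, CH2Cl2, −78 to −20 °C
Reagents that add atoms: trifluoromethanesulfonic anhydride, O=S(=O)(OS(=O)(=O)C(F)(F)F)C(F)(F)F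
Why: O-sulfonylation of a primary alcohol (triflation) leaves the stereocentre and the bromide untouched and installs a leaving group far more reactive than bromide for a chemoselective coupling.

Step 2
Reactants: 2 (2R)-3-bromo-2-methylpropyl trifluoromethanesulfonate; 3 (5-bromopentyl)benzene
Product: 5 [(7R)-8-bromo-7-methyloctyl]benzene, via Grignard reagent 4 (not isolated)
Conditions: 3, Mg, Et2O; then 2, Li2CuCl4 (cat.), THF, −78 to 0 °C
Reagents that add atoms: none
Why: copper-catalysed sp3–sp3 cross-coupling of an alkyl Grignard reagent with a primary triflate should occur at the triflate carbon only, the bromide being inert at low temperature, and the stereocentre is not involved.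

Step 3
Reactants: 5 [(7R)-8-bromo-7-methyloctyl]benzene; 6 prop-2-yn-1-ol
Product: 8 (4R)-4-methyl-2-methylidene-10-phenyldecan-1-ol, via Grignard reagent 7 (not isolated)
Conditions: 5, Mg, THF; 6 pre-treated with MeMgCl (1 equiv), then 7 (1.5 equiv), CuI (10 mol%), THF, −10 °C to rt; aq. NH4Cl
Reagents that add atoms: none
Why: copper-catalysed anti carbomagnesiation of the magnesium alkoxide of propargyl alcohol places the alkyl group on the internal alkyne carbon through a five-membered magnesium chelate and gives the 2-substituted allylic alcohol on protonation.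

Step 4
Reactants: 8 (4R)-4-methyl-2-methylidene-10-phenyldecan-1-ol
Product: 9 {(2S)-2-[(2R)-2-methyl-8-phenyloctyl]oxiran-2-yl}methanol
Conditions: Ti(OiPr)4 (10 mol%), L-(+)-diethyl tartrate (12 mol%), t-BuOOH, 4 Å MS, CH2Cl2, −25 °C
Reagents that add atoms: tert-butyl hydroperoxide, CC(C)(C)OO
Why: Sharpless asymmetric epoxidation of a 2-substituted allylic alcohol, in which the L-(+)-tartrate titanium catalyst should deliver oxygen to the face that gives the (S) glycidol (as with 2-methylprop-2-en-1-ol), so C5 is created under reagent control.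

Step 5
Reactants: 9 {(2S)-2-[(2R)-2-methyl-8-phenyloctyl]oxiran-2-yl}methanol
Product: 10 (2R)-2-[(2R)-2-methyl-8-phenyloctyl]pent-4-yne-1,2-diol
Conditions: LiC≡CH·H2NCH2CH2NH2 (excess), DMSO, rt
Reagents that add atoms: lithium acetylide ethylenediamine complex, [Li]C#C.NCCN
Why: SN2 opening of the epoxide at its unsubstituted CH2 by acetylide leaves the C5–O bond untouched (a Payne rearrangement of this 2,2-disubstituted glycidol is degenerate and returns the same enantiomer), so the tertiary carbinol keeps its configuration.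

Step 6
Reactants: 10 (2R)-2-[(2R)-2-methyl-8-phenyloctyl]pent-4-yne-1,2-diol
Product: 11 (2R)-1,2-bis[(tert-butyldimethylsilyl)oxy]-2-[(2R)-2-methyl-8-phenyloctyl]pent-4-yne
Conditions: TBSOTf, 2,6-lutidine, CH2Cl2, 0 °C to rt
Reagents that add atoms: tert-butyldimethylsilyl trifluoromethanesulfonate, CC(C)(C)[Si](C)(C)OS(=O)(=O)C(F)(F)F
Why: silyl triflate silylation protects both the primary and the hindered tertiary hydroxyl, so the diol can neither bind titanium in step 8 nor compete as a nucleophile in step 10.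

Step 7
Reactants: 11 (2R)-1,2-bis[(tert-butyldimethylsilyl)oxy]-2-[(2R)-2-methyl-8-phenyloctyl]pent-4-yne
Product: 13 (2E,5R)-5,6-bis[(tert-butyldimethylsilyl)oxy]-3-methyl-5-[(2R)-2-methyl-8-phenyloctyl]hex-2-en-1-ol, via alkenylalane 12 (not isolated)
Conditions: Me3Al, Cp2ZrCl2 (cat.), CH2Cl2, 0 °C to rt; then n-BuLi, (CH2O)n, THF, −78 °C to rt
Reagents that add atoms: trimethylaluminium, C[Al](C)C; formaldehyde (from paraformaldehyde), C=O
Why: Negishi zirconium-catalysed syn carboalumination puts methyl on the internal alkyne carbon and aluminium on the terminal one, and the alanate formed with n-BuLi adds to formaldehyde with retention to give the (E)-trisubstituted allylic alcohol.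

Step 8
Reactants: 13 (2E,5R)-5,6-bis[(tert-butyldimethylsilyl)oxy]-3-methyl-5-[(2R)-2-methyl-8-phenyloctyl]hex-2-en-1-ol
Product: 14 {(2S,3S)-3-{(2R)-2,3-bis[(tert-butyldimethylsilyl)oxy]-2-[(2R)-2-methyl-8-phenyloctyl]propyl}-3-methyloxiran-2-yl}methanol
Conditions: Ti(OiPr)4 (10 mol%), L-(+)-diethyl tartrate (12 mol%), t-BuOOH, 4 Å MS, CH2Cl2, −20 °C
Reagents that add atoms: tert-butyl hydroperoxide, CC(C)(C)OO
Why: Sharpless asymmetric epoxidation of an (E)-trisubstituted allylic alcohol of the geraniol type, where L-(+)-tartrate should give the (2S,3S) epoxide and so set C3 under reagent control irrespective of the remote C5 and C7 centres.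

Step 9
Reactants: 14 {(2S,3S)-3-{(2R)-2,3-bis[(tert-butyldimethylsilyl)oxy]-2-[(2R)-2-methyl-8-phenyloctyl]propyl}-3-methyloxiran-2-yl}methanol
Product: 15 (3R,5R)-5,6-bis[(tert-butyldimethylsilyl)oxy]-3-methyl-5-[(2R)-2-methyl-8-phenyloctyl]hexane-1,3-diol
Conditions: NaAlH2(OCH2CH2OCH3)2, THF, 0 °C
Reagents that add atoms: none
Why: hydroxyl-directed reductive opening of a 2,3-epoxy alcohol delivers hydride intramolecularly to C2 and gives the 1,3-diol, leaving the tertiary C3–O bond and its configuration intact.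

Step 10
Reactants: 15 (3R,5R)-5,6-bis[(tert-butyldimethylsilyl)oxy]-3-methyl-5-[(2R)-2-methyl-8-phenyloctyl]hexane-1,3-diol
Product: 17 (2R)-2-{(2R)-2,3-bis[(tert-butyldimethylsilyl)oxy]-2-[(2R)-2-methyl-8-phenyloctyl]propyl}-2-methyloxetane, via primary tosylate 16 (not isolated)
Conditions: n-BuLi (1 equiv), TsCl (1 equiv), THF, 0 °C; then n-BuLi (1 equiv), 0 to 50 °C
Reagents that add atoms: none
Why: selective sulfonylation of the primary alkoxide followed by intramolecular Williamson etherification (4-exo-tet) by the tertiary alkoxide closes the oxetane with retention at C3, since only the primary C1–O bond is broken.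

Step 11
Reactants: 17 (2R)-2-{(2R)-2,3-bis[(tert-butyldimethylsilyl)oxy]-2-[(2R)-2-methyl-8-phenyloctyl]propyl}-2-methyloxetane
Product: 18 (2R)-3-[(2R)-2-methyloxetan-2-yl]-2-[(2R)-2-methyl-8-phenyloctyl]propane-1,2-diol
Conditions: TBAF, THF, rt to 50 °C
Reagents that add atoms: none
Why: fluoride desilylation frees both hydroxyls under non-acidic conditions that the acid-labile oxetane should tolerate.

Step 12
Reactants: 18 (2R)-3-[(2R)-2-methyloxetan-2-yl]-2-[(2R)-2-methyl-8-phenyloctyl]propane-1,2-diol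
Product: 20 (2R)-2-methyl-2-({(2R)-2-[(2R)-2-methyl-8-phenyloctyl]oxiran-2-yl}methyl)oxetane, via primary tosylate 19 (not isolated)
Conditions: NaH, N-tosylimidazole, THF, 0 °C to rt
Reagents that add atoms: none
Why: one-pot selective tosylation of the primary hydroxyl and 3-exo-tet closure by the tertiary alkoxide give the 2,2-disubstituted epoxide with retention at C5, since only the primary C–O bond is broken.

Step 13
Reactants: 20 (2R)-2-methyl-2-({(2R)-2-[(2R)-2-methyl-8-phenyloctyl]oxiran-2-yl}methyl)oxetane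
Product: 22 2-{(3S,5S)-5-(hydroxymethyl)-3-methyl-5-[(2R)-2-methyl-8-phenyloctyl]-1,2-dioxolan-3-yl}ethan-1-ol, via hydroperoxide 21 (not isolated)
Conditions: anhydrous H2O2 in Et2O (excess), H3PMo12O40 (5 mol%), 0 °C to rt, one flask
Reagents that add atoms: hydrogen peroxide, OO
Why: The acid-activated epoxide is opened by H2O2 at the tertiary carbon C5 with inversion (SN2-like, loose transition state) to give hydroperoxide 21; its terminal oxygen then attacks the protonated oxetane at the tertiary carbon C3 from the face opposite the departing ring oxygen, which forms the O2–C3 bond, closes the 1,2-dioxolane and releases the C1 hydroxyl. The closest known reaction types are the heteropolyacid-catalysed perhydrolysis of 2,2-disubstituted epoxides to tertiary β-hydroxy hydroperoxides and the acid-promoted intramolecular opening of oxetanes by pendant hydroperoxides. The dioxolane closes in the 5-exo-tet mode (O–O–C5–C4–C3). C5 is fixed by the (R) epoxide carbon and C3 by the (R) oxetane carbon of 20, each inverted once, so the (3S,5S) diol 22 with the C3 arm and the C5 hydroxymethyl cis should result without any external control element. The step needs attack at the tertiary rather than the primary epoxide carbon (secured by acid catalysis and the cation-stabilising substitution), reaction of the epoxide before the oxetane (the three-membered ring is the more reactive under these conditions), and closure by the hydroperoxide rather than by the neighbouring primary hydroxyl (the hydroperoxide oxygen is the stronger nucleophile through the alpha effect and sits one atom further from the congested C5).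

Step 14
Reactants: 22 2-{(3S,5S)-5-(hydroxymethyl)-3-methyl-5-[(2R)-2-methyl-8-phenyloctyl]-1,2-dioxolan-3-yl}ethan-1-ol
Product: 23 {(3R,5S)-5-(hydroxymethyl)-3-methyl-5-[(2R)-2-methyl-8-phenyloctyl]-1,2-dioxolan-3-yl}acetic acid
Conditions: TEMPO (cat.), PhI(OAc)2, MeCN/H2O, 0 °C
Reagents that add atoms: water, O
Why: oxoammonium (TEMPO) oxidation of a primary alcohol to the acid via the aldehyde hydrate is sterically demanding, so it should take the unhindered C1 hydroxyl, leave the neopentyl C5 hydroxymethyl and spare the peroxide.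

Step 15
Reactants: 23 {(3R,5S)-5-(hydroxymethyl)-3-methyl-5-[(2R)-2-methyl-8-phenyloctyl]-1,2-dioxolan-3-yl}acetic acid
Product: 24 methyl {(3R,5S)-5-(hydroxymethyl)-3-methyl-5-[(2R)-2-methyl-8-phenyloctyl]-1,2-dioxolan-3-yl}acetate
Conditions: TMSCHN2, PhMe/MeOH, 0 °C
Reagents that add atoms: (trimethylsilyl)diazomethane, C[Si](C)(C)C=[N+]=[N-]
Why: diazoalkane esterification is neutral and fast, so neither the peroxide nor the β-peroxy ester (prone to base-induced retro-addition) is endangered.

Step 16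
Reactants: 24 methyl {(3R,5S)-5-(hydroxymethyl)-3-methyl-5-[(2R)-2-methyl-8-phenyloctyl]-1,2-dioxolan-3-yl}acetate
Product: 26 methyl {(3R,5S)-5-(iodomethyl)-3-methyl-5-[(2R)-2-methyl-8-phenyloctyl]-1,2-dioxolan-3-yl}acetate, via triflate 25 (not isolated)
Conditions: Tf2O, 2,6-lutidine, CH2Cl2, −78 °C; then Bu4NI, −78 °C to rt
Reagents that add atoms: tetrabutylammonium iodide, CCCC[N+](CCCC)(CCCC)CCCC.[I-]
Why: triflation followed by Finkelstein-type SN2 displacement by iodide uses the best leaving group to overcome the neopentyl hindrance, avoids phosphines that could deoxygenate the peroxide, and the β-oxygen substituents disfavour ionisation of the triflate.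

Step 17
Reactants: 26 methyl {(3R,5S)-5-(iodomethyl)-3-methyl-5-[(2R)-2-methyl-8-phenyloctyl]-1,2-dioxolan-3-yl}acetate
Product: 27 methyl {(3R,5S)-3,5-dimethyl-5-[(2R)-2-methyl-8-phenyloctyl]-1,2-dioxolan-3-yl}acetate
Conditions: Bu3SnH (excess, high concentration), Et3B/air (cat.), toluene, rt
Reagents that add atoms: none
Why: radical chain dehalogenation, in which iodine abstraction by the stannyl radical is much faster than its attack on the O–O bond and a high stannane concentration should trap the β-peroxy primary radical by hydrogen transfer before it can close onto oxygen, leaving the C5 methyl without touching any stereocentre.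

**Compound list**

1 | (2R)-3-bromo-2-methylpropan-1-ol | OC[C@@H](C)CBr | starting material
2 | (2R)-3-bromo-2-methylpropyl trifluoromethanesulfonate | FC(F)(F)S(=O)(=O)OC[C@@H](C)CBr | intermediate
3 | (5-bromopentyl)benzene | BrCCCCCc1ccccc1 | starting material
4 | (5-phenylpentyl)magnesium bromide | Br[Mg]CCCCCc1ccccc1 | intermediate (not isolated)
5 | [(7R)-8-bromo-7-methyloctyl]benzene | BrC[C@H](C)CCCCCCc1ccccc1 | intermediate
6 | prop-2-yn-1-ol | OCC#C | starting material
7 | [(2R)-2-methyl-8-phenyloctyl]magnesium bromide | Br[Mg]C[C@H](C)CCCCCCc1ccccc1 | intermediate (not isolated)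
8 | (4R)-4-methyl-2-methylidene-10-phenyldecan-1-ol | OCC(=C)C[C@H](C)CCCCCCc1ccccc1 | intermediate
9 | {(2S)-2-[(2R)-2-methyl-8-phenyloctyl]oxiran-2-yl}methanol | OC[C@]1(CO1)C[C@H](C)CCCCCCc2ccccc2 | intermediate
10 | (2R)-2-[(2R)-2-methyl-8-phenyloctyl]pent-4-yne-1,2-diol | OC[C@](O)(CC#C)C[C@H](C)CCCCCCc1ccccc1 | intermediate
11 | (2R)-1,2-bis[(tert-butyldimethylsilyl)oxy]-2-[(2R)-2-methyl-8-phenyloctyl]pent-4-yne | CC(C)(C)[Si](C)(C)OC[C@](O[Si](C)(C)C(C)(C)C)(CC#C)C[C@H](C)CCCCCCc1ccccc1 | intermediate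
12 | dimethyl{(1E,4R)-4,5-bis[(tert-butyldimethylsilyl)oxy]-2-methyl-4-[(2R)-2-methyl-8-phenyloctyl]pent-1-en-1-yl}alumane | C[Al](C)/C=C(\C)C[C@](CO[Si](C)(C)C(C)(C)C)(O[Si](C)(C)C(C)(C)C)C[C@H](C)CCCCCCc1ccccc1 | intermediate (not isolated)
13 | (2E,5R)-5,6-bis[(tert-butyldimethylsilyl)oxy]-3-methyl-5-[(2R)-2-methyl-8-phenyloctyl]hex-2-en-1-ol | OC/C=C(\C)C[C@](CO[Si](C)(C)C(C)(C)C)(O[Si](C)(C)C(C)(C)C)C[C@H](C)CCCCCCc1ccccc1 | intermediate
14 | {(2S,3S)-3-{(2R)-2,3-bis[(tert-butyldimethylsilyl)oxy]-2-[(2R)-2-methyl-8-phenyloctyl]propyl}-3-methyloxiran-2-yl}methanol | OC[C@@H]1O[C@@]1(C)C[C@](CO[Si](C)(C)C(C)(C)C)(O[Si](C)(C)C(C)(C)C)C[C@H](C)CCCCCCc2ccccc2 | intermediate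
15 | (3R,5R)-5,6-bis[(tert-butyldimethylsilyl)oxy]-3-methyl-5-[(2R)-2-methyl-8-phenyloctyl]hexane-1,3-diol | OCC[C@@](C)(O)C[C@](CO[Si](C)(C)C(C)(C)C)(O[Si](C)(C)C(C)(C)C)C[C@H](C)CCCCCCc1ccccc1 | intermediate
16 | (3R,5R)-5,6-bis[(tert-butyldimethylsilyl)oxy]-3-hydroxy-3-methyl-5-[(2R)-2-methyl-8-phenyloctyl]hexyl 4-methylbenzenesulfonate | Cc1ccc(cc1)S(=O)(=O)OCC[C@@](C)(O)C[C@](CO[Si](C)(C)C(C)(C)C)(O[Si](C)(C)C(C)(C)C)C[C@H](C)CCCCCCc2ccccc2 | intermediate (not isolated)
17 | (2R)-2-{(2R)-2,3-bis[(tert-butyldimethylsilyl)oxy]-2-[(2R)-2-methyl-8-phenyloctyl]propyl}-2-methyloxetane | C[C@@]1(CCO1)C[C@](CO[Si](C)(C)C(C)(C)C)(O[Si](C)(C)C(C)(C)C)C[C@H](C)CCCCCCc2ccccc2 | intermediate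
18 | (2R)-3-[(2R)-2-methyloxetan-2-yl]-2-[(2R)-2-methyl-8-phenyloctyl]propane-1,2-diol | OC[C@](O)(C[C@@]1(C)CCO1)C[C@H](C)CCCCCCc2ccccc2 | intermediate
19 | (2R)-2-hydroxy-3-[(2R)-2-methyloxetan-2-yl]-2-[(2R)-2-methyl-8-phenyloctyl]propyl 4-methylbenzenesulfonate | Cc1ccc(cc1)S(=O)(=O)OC[C@](O)(C[C@@]2(C)CCO2)C[C@H](C)CCCCCCc3ccccc3 | intermediate (not isolated)
20 | (2R)-2-methyl-2-({(2R)-2-[(2R)-2-methyl-8-phenyloctyl]oxiran-2-yl}methyl)oxetane | C[C@@]1(CCO1)C[C@@]2(CO2)C[C@H](C)CCCCCCc3ccccc3 | intermediate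
21 | (2S)-2-hydroperoxy-3-[(2R)-2-methyloxetan-2-yl]-2-[(2R)-2-methyl-8-phenyloctyl]propan-1-ol | OC[C@@](OO)(C[C@@]1(C)CCO1)C[C@H](C)CCCCCCc2ccccc2 | intermediate (not isolated)
22 | 2-{(3S,5S)-5-(hydroxymethyl)-3-methyl-5-[(2R)-2-methyl-8-phenyloctyl]-1,2-dioxolan-3-yl}ethan-1-ol | OCC[C@@]1(C)C[C@](CO)(C[C@H](C)CCCCCCc2ccccc2)OO1 | intermediate
23 | {(3R,5S)-5-(hydroxymethyl)-3-methyl-5-[(2R)-2-methyl-8-phenyloctyl]-1,2-dioxolan-3-yl}acetic acid | OC(=O)C[C@@]1(C)C[C@](CO)(C[C@H](C)CCCCCCc2ccccc2)OO1 | intermediate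
24 | methyl {(3R,5S)-5-(hydroxymethyl)-3-methyl-5-[(2R)-2-methyl-8-phenyloctyl]-1,2-dioxolan-3-yl}acetate | COC(=O)C[C@@]1(C)C[C@](CO)(C[C@H](C)CCCCCCc2ccccc2)OO1 | intermediate
25 | methyl {(3R,5S)-3-methyl-5-[(2R)-2-methyl-8-phenyloctyl]-5-{[(trifluoromethanesulfonyl)oxy]methyl}-1,2-dioxolan-3-yl}acetate | COC(=O)C[C@@]1(C)C[C@](COS(=O)(=O)C(F)(F)F)(C[C@H](C)CCCCCCc2ccccc2)OO1 | intermediate (not isolated)
26 | methyl {(3R,5S)-5-(iodomethyl)-3-methyl-5-[(2R)-2-methyl-8-phenyloctyl]-1,2-dioxolan-3-yl}acetate | COC(=O)C[C@@]1(C)C[C@](CI)(C[C@H](C)CCCCCCc2ccccc2)OO1 | intermediate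
27 | methyl {(3R,5S)-3,5-dimethyl-5-[(2R)-2-methyl-8-phenyloctyl]-1,2-dioxolan-3-yl}acetate | COC(=O)C[C@@]1(C)C[C@](C)(C[C@H](C)CCCCCCc2ccccc2)OO1 | target

**Step count**

Total steps: 17. Longest linear sequence: 17 steps (1 to 27; 3 enters in step 2 and 6 in step 3).

**Steps most likely to fail**

1. Step 13. What may go wrong: closure of the activated oxetane by the neighbouring primary hydroxyl in place of the hydroperoxide (tetrahydrofuran formation), a second intermolecular perhydrolysis before ring closure, or partial ionisation at the tertiary centres that leaks configuration. Fallback, from 18 back to 27: the ionic perhydrolysis is replaced by radical peroxidation of an alkene that carries no free hydroxyl. Diol 18 is converted with thiocarbonyldiimidazole into the cyclic thionocarbonate F1, and Corey–Winter olefination (P(OMe)3, heat) gives the 1,1-disubstituted alkene F2 with the oxetane intact. Mukaiyama–Isayama hydroperoxysilylation (Co(acac)2 cat., O2, Et3SiH) gives the triethylsilyl peroxide F3 as both C5 epimers, the C5 methyl now coming from hydrogen-atom transfer. Desilylation and acid-promoted 5-exo oxetane opening (HF–pyridine, then cat. camphorsulfonic acid) close the ring with inversion at C3; chromatography should separate the dioxolane alcohol F4 from its C5 epimer. TEMPO/PhI(OAc)2 oxidation gives the acid F5, and TMSCHN2 returns the route at 27. This path gives up control at C5 but needs no deoxygenation.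

2. Step 17. What may go wrong: ring closure of the β-peroxy primary radical onto oxygen with O–O scission (epoxide formation), and stannyl radical attack on the peroxide. Fallback, from 24 back to 27: a polar reduction in place of the radical one. Alcohol 24 is triflated as in step 16 and the triflate 25 is treated directly with Bu4NBH4 (CH2Cl2, 0 °C to rt) for hydride displacement, which should spare the dialkyl peroxide and the methyl ester; this path makes no compound outside the list (F0).

3. Step 14. What may go wrong: loss of chemoselectivity, the neopentyl C5 hydroxymethyl being oxidised along with the C1 hydroxyl. Fallback, from 22 back to 24: differentiation by protection in place of kinetic selection. Diol 22 is silylated twice (TBSCl, imidazole) to the bis-silyl ether F6; the unhindered primary silyl ether is cleaved selectively (HF–pyridine, pyridine, THF, 0 °C) to the mono-silyl alcohol F7. TEMPO/PhI(OAc)2 oxidation of the only free hydroxyl gives the silyloxy acid F8, TMSCHN2 gives the silyloxy ester F9, and buffered TBAF/AcOH returns the route at 24.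

**Further compounds**

F1 | step 13 | (4R)-4-{[(2R)-2-methyloxetan-2-yl]methyl}-4-[(2R)-2-methyl-8-phenyloctyl]-1,3-dioxolane-2-thione | S=C1OC[C@](O1)(C[C@@]2(C)CCO2)C[C@H](C)CCCCCCc3ccccc3
F2 | step 13 | (2S)-2-methyl-2-[(4R)-4-methyl-2-methylidene-10-phenyldecyl]oxetane | C=C(C[C@@]1(C)CCO1)C[C@H](C)CCCCCCc2ccccc2
F3 | step 13 | triethyl{[(4R)-4-methyl-2-{[(2R)-2-methyloxetan-2-yl]methyl}-10-phenyldecan-2-yl]peroxy}silane (both C2 epimers) | CC[Si](CC)(CC)OOC(C)(C[C@@]1(C)CCO1)C[C@H](C)CCCCCCc2ccccc2
F4 | step 13 | 2-{(3S,5S)-3,5-dimethyl-5-[(2R)-2-methyl-8-phenyloctyl]-1,2-dioxolan-3-yl}ethan-1-ol | OCC[C@@]1(C)C[C@](C)(C[C@H](C)CCCCCCc2ccccc2)OO1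
F5 | step 13 | {(3R,5S)-3,5-dimethyl-5-[(2R)-2-methyl-8-phenyloctyl]-1,2-dioxolan-3-yl}acetic acid | OC(=O)C[C@@]1(C)C[C@](C)(C[C@H](C)CCCCCCc2ccccc2)OO1
F6 | step 14 | (3S,5S)-3-{2-[(tert-butyldimethylsilyl)oxy]ethyl}-5-{[(tert-butyldimethylsilyl)oxy]methyl}-3-methyl-5-[(2R)-2-methyl-8-phenyloctyl]-1,2-dioxolane | CC(C)(C)[Si](C)(C)OCC[C@@]1(C)C[C@](CO[Si](C)(C)C(C)(C)C)(C[C@H](C)CCCCCCc2ccccc2)OO1
F7 | step 14 | 2-{(3S,5S)-5-{[(tert-butyldimethylsilyl)oxy]methyl}-3-methyl-5-[(2R)-2-methyl-8-phenyloctyl]-1,2-dioxolan-3-yl}ethan-1-ol | OCC[C@@]1(C)C[C@](CO[Si](C)(C)C(C)(C)C)(C[C@H](C)CCCCCCc2ccccc2)OO1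
F8 | step 14 | {(3R,5S)-5-{[(tert-butyldimethylsilyl)oxy]methyl}-3-methyl-5-[(2R)-2-methyl-8-phenyloctyl]-1,2-dioxolan-3-yl}acetic acid | OC(=O)C[C@@]1(C)C[C@](CO[Si](C)(C)C(C)(C)C)(C[C@H](C)CCCCCCc2ccccc2)OO1
F9 | step 14 | methyl {(3R,5S)-5-{[(tert-butyldimethylsilyl)oxy]methyl}-3-methyl-5-[(2R)-2-methyl-8-phenyloctyl]-1,2-dioxolan-3-yl}acetate | COC(=O)C[C@@]1(C)C[C@](CO[Si](C)(C)C(C)(C)C)(C[C@H](C)CCCCCCc2ccccc2)OO1
F0 | step 17 | none | none
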